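## Analysis of the target

Cinnamtannin A2 is a linear tetramer of (−)-epicatechin: four 2-(3,4-dihydroxyphenyl)chroman-3,5,7-triol units, each with rings A, C and B, joined by three bonds from C4 of one unit to C8 of the next (unit 1 is the top unit with a free C8, unit 4 the terminal unit with a C4 methylene). It has eleven stereocentres: C2 and C3 of every unit (2R,3R, ring B cis to the C3 oxygen) and C4 of units 1–3, where the interflavan bond is β, trans to the C3 oxygen and trans to ring B. The sixteen phenols make the free compound easy to oxidise, acid cleaves the C4–C8 bonds through a C4 cation, and base opens ring C and epimerises C2 once ring B is unprotected, so the assembly has to be carried as benzyl ethers and released last under neutral conditions. The difficulty is to form three C4–C8 bonds with a defined chain length, with C8 and not C6 as the point of attachment, with the 4β configuration, and to repeat the 2,3-cis-3,4-trans pattern of ring C three times. The strategy rests on the fact that in each upper unit C4 is bonded to ring A at C4a, the carbon ortho to O1, while C3 carries oxygen trans to the C4 aryl bond. C4, C3 and C2 of such a unit are therefore the β-carbon, α-carbon and carbonyl carbon of a propenal on C8 of the unit below, O1–C2 is the hemiacetal bond of a phenol to that aldehyde, and ring B is an aryl nucleophile for the hemiacetal carbon.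

## Retrosynthetic reasoning

**37 to 36.** The twenty O–benzyl bonds are cut last. Benzyl is chosen because it leaves by hydrogenolysis at neutral pH, which spares the interflavan bonds and C2; the forward reaction is one global debenzylation.

**36 to 35 and 19.** The bond between C2 of unit 1 and ring B is cut. After the cascade C2 is at the aldehyde oxidation level, so ring B has to arrive as a nucleophile on an oxocarbenium ion. The forward reaction must bring the aryl group in trans to the large C4 substituent, which is the 2,3-cis relation. It must also beat the phloroglucinol-type A rings of the substrate, which are several orders of magnitude more nucleophilic than a plain catechol ether C–H bond. For that reason the aryl group is delivered from boron (19) within an ion pair, and the carbon–boron bond also fixes the position on ring B.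

**35 to 33 to 32.** Only functional groups change. The lactol 32 is masked as methyl acetal 33 before any base is used, because the open hydroxy-aldehyde would epimerise at C3. The benzoate is then exchanged for a benzyl ether (through 34), because a C3 acyloxy group would bridge to C2 and steer the aryl group to the wrong face (2,3-trans).

**32 to 30, 8 and 10 (key disconnection).** Three bonds of unit 1 are cut: C4–C4a, O1–C2 and C3–O. This turns ring C of unit 1 into enal 30, phenol 8 and peroxide 10. The cut is made here because it creates the interflavan stereocentre without a C4 cation and puts the new carbon on a C8 that was chosen earlier. The forward step has to select the face of the enal β-carbon, ortho attack of the phenol, and oxygen delivery to C3 anti to the new aryl group.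

**30 to 28 and 5.** The C8–alkenyl bond is cut. A bromide at C8 and an (E)-alkenyl boronate carrying the masked aldehyde give the enal by cross-coupling and acetal hydrolysis (through 29); the bromine is the only handle the trimer needs.

**28 back to 7.** The same four disconnections remove unit 2 and then unit 3: 28 from 27 and 19; 27 from 25 and 24; 24 from 22, 9 and 10; 22 from 20 and 5; 20 from 15 and 19; 15 from 13 and 12; 12 from 7, 9 and 10. In these rounds the phenol is the bromophenol 9, so that each new unit is born with bromine at C8 and the C8/C6 question never arises on an oligomer.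

**7 to 4, 3 and 1.** Unit 4 comes from the chiral pool: enal 7 from bromide 4 and 5, 4 by bromination of 3, and 3 by benzylation of 1, which supplies C2 and C3 of unit 4.

**9 to 8, and 19 to 16.** The bromophenol comes from 8 by ortho-bromination, the trifluoroborate from aryl bromide 16 by lithiation and borylation.

## Alternatives that were turned down

**Alternative 1:** The disconnection is ring A of unit 4 (C8–C8a, C6–C7 and C4a–C8a). The lowest interflavan bond would already exist as the bond from C4 of unit 3 to an alkyne. In the forward key step diazoketone A3 is irradiated, Wolff rearrangement gives a vinylketene, this adds to the ynol silyl ether of trimer A2, and the 2-vinylcyclobutenone opens and recloses to the phenol A1.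
- For it: attachment at C8 is fixed by construction, ring A is formed with its three oxygens already differentiated, and the step is convergent.
- Against it: it makes only one of the three interflavan bonds, and A2 is itself a trimer whose two bonds need another method. A2 needs an ynol ether on a hindered C4 with β configuration. A1 must still be closed at O1–C2 by substitution at an electron-rich benzylic carbon, which is prone to ionise and scramble C2, and then be desilylated and benzylated. The photolysis has to tolerate fifteen benzyl ethers and electron-rich arenes, and A3 needs its own multistep synthesis with two stereocentres.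
- Comparison: on C8 regiochemistry it is as strong as the chosen route, which fixes C8 through bromine. The chosen route instead uses one repeatable operation for all three interflavan bonds and sets C3 and C4 of each unit by catalyst, in fewer steps overall.

**Alternative 2:** The disconnection is the four O1–C2 bonds, that is all four rings C. In the forward key step the four (Z)-styrenyl double bonds of A5 are epoxidised by a chiral (salen)MnCl complex with NaOCl, fluoride frees the four C8a phenols, and each phenoxide opens its cis-epoxide at the benzylic carbon with inversion to give A4 with 2,3-cis rings.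
- For it: eight stereocentres and four rings are set in one flask, and ring B is in place from the start, so no C2 arylation is needed. On these two points it is stronger than the chosen route.
- Against it: four epoxidations must all take the same course, so selectivity errors multiply, and three of the alkenes sit on a C4 stereocentre that may oppose the catalyst. Stereoisomers of a benzyl ether of about 2 kDa are hardly separable. Hypochlorite can chlorinate the phloroglucinol ethers and oxidise the doubly benzylic C4–H bonds. Epoxides of dialkoxystyrenes open with cationic character, which erodes inversion and allows 5-exo closure. A5, with three diarylmethine stereocentres, leaves the interflavan problem unsolved.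
- Comparison: the chosen route sets two stereocentres per round in isolable intermediates that can be checked before the next unit is added, and it builds the interflavan bonds themselves.

**Alternative 3:** The disconnection is the three C4–C4a bonds, that is rings C of units 1–3. In the forward key step Me3SiOTf ionises the three C4 carbinols of A7; each cation is stabilised by the trioxygenated ring below it and is captured by the ortho carbon of its tethered aryl ether, anti to the C3 benzyloxy group, to give A6.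
- For it: the step is stereoconvergent, the C4–C8 bonds exist beforehand so regiochemistry is fixed, and the reaction type is known. A6 is identical with 36, one step from the target. In precedent and directness of the endgame it is stronger than the chosen route.
- Against it: the C4 cations are the intermediates of acid-induced interflavan scrambling, and they can lose the C3 proton or be trapped intermolecularly. Three cyclisations in one molecule each depend on substrate control alone. A7 holds three benzylic aryl alkyl ether bonds of defined configuration and three C2/C3 pairs that must be made one after another in a long acyclic sequence.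
- Comparison: the chosen route never generates a cation at C4, sets C4 under catalyst control, and grows the chain by four repeating operations from cheap components.

Key step: step 16

**Remarks**
- Abbreviations: Bn = benzyl, Bz = benzoyl; "penta-O-benzyl-epicatechin" means the 3,5,7,3',4'-pentabenzyl ether of (2R,3R)-epicatechin; the newest unit is unit 3 at the dimer stage and unit 2 at the trimer stage.
- Assumption: C2 of all lactols and methyl acetals is an anomer mixture and is left undefined in the SMILES.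
- Assumption: C3 is taken to be set kinetically by the enamine catalyst. On the steric-shielding model of 2-(diarylsilyloxymethyl)pyrrolidine enamines, the 3R centre (oxygen anti to the C4 aryl group) requires the (R)-configured pyrrolidine; the (S) enantiomer would give the opposite sense.

## Route

Step 1
Reactants: 1 (−)-epicatechin
Product: 3 3,5,7,3',4'-penta-O-benzyl-(−)-epicatechin, via tetra-O-benzyl-epicatechin 2 (not isolated)
Conditions: BnBr (excess), K2CO3, DMF, rt; then NaH, 0 °C → rt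
Reagents that add atoms: benzyl bromide, BrCc1ccccc1
Why: Williamson ether synthesis; the four phenols are alkylated under carbonate conditions that do not open ring C, and the secondary C3 hydroxyl reacts only after NaH is added, so no stereocentre is touched.

Step 2
Reactants: 3 penta-O-benzyl-epicatechin
Product: 4 8-bromo-3,5,7,3',4'-penta-O-benzyl-(−)-epicatechin
Conditions: NBS (1.0 equiv), CH2Cl2, −78 → −20 °C
Reagents that add atoms: N-bromosuccinimide, O=C1CCC(=O)N1Br
Why: Electrophilic aromatic bromination; C8 of a 5,7-dialkoxychroman is activated by three oxygens and less hindered than C6, which lies between two benzyloxy groups, so one equivalent at low temperature should stop at the 8-bromide.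

Step 3
Reactants: 4 8-bromo-penta-O-benzyl-epicatechin; 5 (E)-2-(3,3-diethoxyprop-1-en-1-yl)-4,4,5,5-tetramethyl-1,3,2-dioxaborolane
Product: 7 (E)-3-(penta-O-benzyl-epicatechin-8-yl)prop-2-enal, via diethyl acetal 6 (not isolated)
Conditions: Pd(OAc)2 (5 mol %), 2-dicyclohexylphosphino-2',6'-dimethoxybiphenyl (SPhos, 10 mol %), K3PO4, toluene/H2O, 90 °C; then 1 M HCl, THF, rt
Reagents that add atoms: water, O
Why: Suzuki–Miyaura coupling; the electron-rich biarylphosphine lets zerovalent palladium insert into the di-ortho-oxygenated aryl bromide, the alkenyl group is transferred with retention of the E geometry, and dilute acid hydrolyses the conjugated acetal without touching benzyl ethers.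

Step 4
Reactants: 8 3,5-bis(benzyloxy)phenol
Product: 9 3,5-bis(benzyloxy)-2-bromophenol
Conditions: NBS (1.0 equiv), i-Pr2NH (10 mol %), CH2Cl2, −78 → 0 °C
Reagents that add atoms: N-bromosuccinimide, O=C1CCC(=O)N1Br
Why: Amine-mediated ortho-bromination of a phenol; the N-bromoamine is hydrogen-bonded to the hydroxyl and delivers bromine to the neighbouring carbon rather than to the carbon between the two benzyloxy groups, and the para isomer is removed by chromatography.

Step 5
Reactants: 7 monomer enal; 9 3,5-bis(benzyloxy)-2-bromophenol; 10 dibenzoyl peroxide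
Product: 12 dimer-stage 3-benzoyloxy lactol (3R; benzoate trans to the C4 aryl group; bromine at C8; anomer mixture), via chroman-2-ol 11 (not isolated)
Conditions: 9 (1.3 equiv), (2S,5S)-5-benzyl-2-tert-butyl-3-methylimidazolidin-4-one·CF3CO2H (20 mol %), wet CHCl3, −20 °C → rt; then (R)-2-[diphenyl(trimethylsilyloxy)methyl]pyrrolidine (30 mol %), hydroquinone (10 mol %), 10 (2 equiv), THF, 0 °C
Reagents that add atoms: none
Why: Proposed new method: the iminium ion of 7 with the imidazolidinone is attacked at its β-carbon by the only free ortho carbon of 9 on the face away from the benzyl and tert-butyl groups, the phenol oxygen closes on the aldehyde carbon to lactol 11, and the open-chain aldehyde in equilibrium with 11 is then benzoyloxylated at C3 through its enamine with the (R)-pyrrolidine on the face opposite the diphenyl(silyloxy)methyl group, after which the lactol recloses; the closest known reaction types are the iminium-catalysed Friedel–Crafts/hemiacetalisation of electron-rich phenols with enals and the enamine-catalysed α-benzoyloxylation of aldehydes, which have not been merged in one flask on a lactol; C4 is set by the first amine and C3 by the second.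

Step 6
Reactants: 12 dimer-stage 3-benzoyloxy lactol
Product: 13 methyl acetal of 12 (2-methoxy, anomer mixture)
Conditions: MeOH/CH2Cl2, PPTS (cat.), 3 Å MS, rt
Reagents that add atoms: methanol, CO
Why: Acid-catalysed acetalisation of a lactol (Fischer-type glycosidation); the acetal removes the ring-chain equilibrium with the hydroxy-aldehyde, so the base used next cannot epimerise C3, and the mild acid leaves the interflavan bond intact.

Step 7
Reactants: 13 methyl acetal benzoate
Product: 15 (3R)-3,5,7-tris(benzyloxy)-8-bromo-2-methoxy-4-(penta-O-benzyl-epicatechin-8-yl)chroman, via 3-hydroxy acetal 14 (not isolated)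
Conditions: NaOMe (cat.), MeOH/THF, rt; evaporate; then NaH, BnBr, n-Bu4NI, DMF, 0 °C → rt
Reagents that add atoms: benzyl bromide, BrCc1ccccc1
Why: Zemplén transesterification followed by Williamson etherification; the participating benzoate is replaced by a non-participating benzyl ether, which the C2 arylation requires, and C3 cannot epimerise because C2 is an acetal.

Step 8
Reactants: 16 4-bromo-1,2-bis(benzyloxy)benzene
Product: 19 potassium [3,4-bis(benzyloxy)phenyl]trifluoroborate, via aryllithium 17 (not isolated), via lithium aryltriisopropoxyborate 18 (not isolated)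
Conditions: n-BuLi, THF, −78 °C; B(O-i-Pr)3, −78 °C → rt; then KHF2, MeOH/H2O, rt
Reagents that add atoms: triisopropyl borate, CC(C)OB(OC(C)C)OC(C)C; potassium hydrogen difluoride, [K+].F[H-]F
Why: Bromine–lithium exchange, borylation with a trialkyl borate and fluoride exchange with KHF2 is the standard preparation of a potassium aryltrifluoroborate.

Step 9
Reactants: 15 dimer-stage 3-O-benzyl methyl acetal; 19 potassium [3,4-bis(benzyloxy)phenyl]trifluoroborate
Product: 20 8-bromo-deca-O-benzyl-[epicatechin-(4β→8)-epicatechin] (bromine on C8 of the upper unit)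
Conditions: 19 (3 equiv), BF3·OEt2 (3 equiv), CH2Cl2/MeCN, −40 → 0 °C
Reagents that add atoms: none
Why: Lewis-acid-mediated C-arylation of a cyclic acetal with an aryltrifluoroborate (C-glycosylation type); BF3 converts 19 into the aryldifluoroborane, which takes up the methoxy group and hands its aryl group to the oxocarbenium carbon within the ion pair, faster than any A ring can intervene. The aryl group enters on the face away from the large C4 substituent, through the half-chair with the C3 benzyloxy group pseudo-equatorial, and the benzyl ether cannot bridge, so C2 is set trans to the C4 aryl group and cis to the C3 oxygen.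

Step 10
Reactants: 20 8-bromo dimer; 5 (E)-2-(3,3-diethoxyprop-1-en-1-yl)-4,4,5,5-tetramethyl-1,3,2-dioxaborolane
Product: 22 (E)-3-{deca-O-benzyl-[epicatechin-(4β→8)-epicatechin]-8-yl}prop-2-enal, via diethyl acetal 21 (not isolated)
Conditions: Pd(OAc)2 (5 mol %), SPhos (10 mol %), K3PO4, toluene/H2O, 90 °C; then 1 M HCl, THF, rt
Reagents that add atoms: water, O
Why: Suzuki–Miyaura coupling as in step 3; the only carbon–bromine bond is at C8 of the upper unit, and the brief acid treatment at room temperature is too mild to ionise the interflavan bond of the benzyl ether.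

Step 11
Reactants: 22 dimer enal; 9 3,5-bis(benzyloxy)-2-bromophenol; 10 dibenzoyl peroxide
Product: 24 trimer-stage 3-benzoyloxy lactol (3R; benzoate trans to the C4 aryl group; bromine at C8; anomer mixture), via chroman-2-ol 23 (not isolated)
Conditions: as step 5
Reagents that add atoms: none
Why: Proposed new method: the same two-amine sequence as in step 5, iminium-catalysed Friedel–Crafts addition of the free ortho carbon of 9 to the β-carbon of 22 with lactol closure to 23, then enamine-catalysed benzoyloxylation at C3 by 10; the closest known types are again the phenol/enal Friedel–Crafts/hemiacetalisation and the α-benzoyloxylation of aldehydes; C4 and C3 are set by the two catalysts, not by the remote unit 4.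

Step 12
Reactants: 24 trimer-stage 3-benzoyloxy lactol
Product: 25 methyl acetal of 24
Conditions: MeOH/CH2Cl2, PPTS (cat.), 3 Å MS, rt
Reagents that add atoms: methanol, CO
Why: Acid-catalysed acetalisation as in step 6.

Step 13
Reactants: 25 methyl acetal benzoate
Product: 27 trimer-stage 3-O-benzyl methyl acetal, via 3-hydroxy acetal 26 (not isolated)
Conditions: NaOMe (cat.), MeOH/THF, rt; evaporate; then NaH, BnBr, n-Bu4NI, DMF, 0 °C → rt
Reagents that add atoms: benzyl bromide, BrCc1ccccc1
Why: Zemplén transesterification and Williamson etherification as in step 7.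

Step 14
Reactants: 27 trimer-stage 3-O-benzyl methyl acetal; 19 potassium [3,4-bis(benzyloxy)phenyl]trifluoroborate
Product: 28 8-bromo-pentadeca-O-benzyl-[epicatechin-(4β→8)-epicatechin-(4β→8)-epicatechin] (bromine on C8 of the top unit)
Conditions: 19 (3 equiv), BF3·OEt2 (3 equiv), CH2Cl2/MeCN, −40 → 0 °C
Reagents that add atoms: none
Why: Lewis-acid-mediated C-arylation of the cyclic acetal as in step 9; C2 of unit 2 is set trans to the C4 aryl group for the same steric and conformational reasons.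

Step 15
Reactants: 28 8-bromo trimer; 5 (E)-2-(3,3-diethoxyprop-1-en-1-yl)-4,4,5,5-tetramethyl-1,3,2-dioxaborolane
Product: 30 (E)-3-{pentadeca-O-benzyl-[epicatechin-(4β→8)-epicatechin-(4β→8)-epicatechin]-8-yl}prop-2-enal, via diethyl acetal 29 (not isolated)
Conditions: Pd(OAc)2 (5 mol %), SPhos (10 mol %), K3PO4, toluene/H2O, 90 °C; then 1 M HCl, THF, rt
Reagents that add atoms: water, O
Why: Suzuki–Miyaura coupling and acetal hydrolysis as in steps 3 and 10.

Step 16
Reactants: 30 trimer enal; 8 3,5-bis(benzyloxy)phenol; 10 dibenzoyl peroxide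
Product: 32 tetramer-stage 3-benzoyloxy lactol (unit 1 without ring B; 3R; benzoate trans to the C4 aryl group; anomer mixture), via chroman-2-ol 31 (not isolated)
Conditions: 8 (1.5 equiv), (2S,5S)-5-benzyl-2-tert-butyl-3-methylimidazolidin-4-one·CF3CO2H (20 mol %), wet CHCl3, −20 °C → rt; then (R)-2-[diphenyl(trimethylsilyloxy)methyl]pyrrolidine (30 mol %), hydroquinone (10 mol %), 10 (2 equiv), THF, 0 °C
Reagents that add atoms: none
Why: Proposed new method: The imidazolidinone salt condenses with enal 30 to the E-iminium ion, whose benzyl and tert-butyl groups cover one face, and phenol 8 adds through a carbon ortho to its hydroxyl to the β-carbon on the open face, which forms C4–C4a and sets C4 as in a 4β-linked unit. Hydrolysis and attack of the phenol oxygen on the aldehyde carbon then form O1–C2 and close ring C of unit 1 as lactol 31 by 6-exo-trig addition to the carbonyl group. The small open-chain aldehyde share of 31 condenses with the pyrrolidine to the E-enamine, the diphenyl(silyloxy)methyl group covers one face, and peroxide 10 delivers a benzoyloxy group to C3 on the other face, which forms C3–O with the 3R configuration, trans to the C4 aryl group; reclosure gives 32, in which C3 is no longer epimerisable. The closest known reaction types are the iminium-catalysed Friedel–Crafts/hemiacetalisation of electron-rich phenols with enals to 4-arylchroman-2-ols and the enamine-catalysed α-benzoyloxylation of aldehydes with dibenzoyl peroxide; their one-flask union with two amines on a lactol is new. C4 is controlled by the imidazolidinone and C3 by the pyrrolidine, chosen so that oxygen arrives anti to the aryl group that entered first, while C2 is an uncontrolled hemiacetal centre that is replaced later. The step needs ortho attack of the phenol, secured because only ortho attack can end in the lactol and because the para carbon lies between two benzyloxy groups, and it needs mono-alkylation, secured by the excess of 8 and by conversion of the phenol into a lactol ether. The choice between C8 and C6 of unit 2 is not made here, because the enal carbon was placed on C8 through the bromide of 28. The peroxide is added only after the phenol has been consumed, since electron-rich phenols and the amines are themselves oxidised by it.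

Step 17
Reactants: 32 tetramer-stage 3-benzoyloxy lactol
Product: 33 methyl acetal of 32
Conditions: MeOH/CH2Cl2, PPTS (cat.), 3 Å MS, rt
Reagents that add atoms: methanol, CO
Why: Acid-catalysed acetalisation as in step 6; it protects C3 against epimerisation in the next step.

Step 18
Reactants: 33 methyl acetal benzoate
Product: 35 tetramer-stage 3-O-benzyl methyl acetal, via 3-hydroxy acetal 34 (not isolated)
Conditions: NaOMe (cat.), MeOH/THF, rt; evaporate; then NaH, BnBr, n-Bu4NI, DMF, 0 °C → rt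
Reagents that add atoms: benzyl bromide, BrCc1ccccc1
Why: Zemplén transesterification and Williamson etherification as in step 7; the benzyl ether is non-participating and leaves in the final hydrogenolysis with all the others.

Step 19
Reactants: 35 tetramer-stage 3-O-benzyl methyl acetal; 19 potassium [3,4-bis(benzyloxy)phenyl]trifluoroborate
Product: 36 eicosa-O-benzyl cinnamtannin A2 (all phenols and all 3-hydroxyls benzylated)
Conditions: 19 (3 equiv), BF3·OEt2 (3 equiv), CH2Cl2/MeCN, −40 → 0 °C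
Reagents that add atoms: none
Why: Lewis-acid-mediated C-arylation of the cyclic acetal as in step 9; delivery of the aryl group from boron within the ion pair matters most here, because ring A of unit 1 has two free nucleophilic positions, and C2 of unit 1 is set trans to the C4 aryl group and cis to the C3 oxygen.

Step 20
Reactants: 36 eicosa-O-benzyl cinnamtannin A2
Product: 37 cinnamtannin A2
Conditions: H2 (1 atm), Pd(OH)2 on carbon, THF/MeOH/H2O, rt
Reagents that add atoms: none
Why: Hydrogenolysis of aryl and alkyl benzyl ethers under neutral conditions; no stereocentre is benzylic to a cleavable C–O bond other than the ring ether, which is not cleaved under these mild conditions, and the interflavan bonds are stable in the absence of acid.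

## Compound list

1 | (−)-epicatechin | Oc1cc(O)c2c(c1)O[C@H](c1ccc(O)c(O)c1)[C@H](O)C2 | starting material
2 | 5,7,3',4'-tetra-O-benzyl-(−)-epicatechin | C(c3ccccc3)Oc1cc(OCc3ccccc3)c2c(c1)O[C@H](c1ccc(OCc3ccccc3)c(OCc3ccccc3)c1)[C@H](O)C2 | intermediate
3 | 3,5,7,3',4'-penta-O-benzyl-(−)-epicatechin | C(c3ccccc3)Oc1cc(OCc3ccccc3)c2c(c1)O[C@H](c1ccc(OCc3ccccc3)c(OCc3ccccc3)c1)[C@H](OCc3ccccc3)C2 | intermediate
4 | 8-bromo-3,5,7,3',4'-penta-O-benzyl-(−)-epicatechin | Brc1c(OCc3ccccc3)cc(OCc3ccccc3)c2c1O[C@H](c1ccc(OCc3ccccc3)c(OCc3ccccc3)c1)[C@H](OCc3ccccc3)C2 | intermediate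
5 | (E)-2-(3,3-diethoxyprop-1-en-1-yl)-4,4,5,5-tetramethyl-1,3,2-dioxaborolane | CCOC(OCC)/C=C/B1OC(C)(C)C(C)(C)O1 | starting material
6 | 8-[(E)-3,3-diethoxyprop-1-enyl]-penta-O-benzyl-epicatechin | CCOC(OCC)/C=C/c1c(OCc3ccccc3)cc(OCc3ccccc3)c2c1O[C@H](c1ccc(OCc3ccccc3)c(OCc3ccccc3)c1)[C@H](OCc3ccccc3)C2 | intermediate
7 | (E)-3-(penta-O-benzyl-epicatechin-8-yl)prop-2-enal | O=C/C=C/c1c(OCc3ccccc3)cc(OCc3ccccc3)c2c1O[C@H](c1ccc(OCc3ccccc3)c(OCc3ccccc3)c1)[C@H](OCc3ccccc3)C2 | intermediate
8 | 3,5-bis(benzyloxy)phenol | Oc1cc(OCc2ccccc2)cc(OCc2ccccc2)c1 | starting material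
9 | 3,5-bis(benzyloxy)-2-bromophenol | Oc1cc(OCc2ccccc2)cc(OCc2ccccc2)c1Br | intermediate
10 | dibenzoyl peroxide | O=C(OOC(=O)c1ccccc1)c1ccccc1 | starting material
11 | 5,7-bis(benzyloxy)-8-bromo-4-(penta-O-benzyl-epicatechin-8-yl)chroman-2-ol, C4 as in a 4β-linked unit, C3 unsubstituted, anomer mixture | Brc1c(OCc3ccccc3)cc(OCc3ccccc3)c2c1OC(O)C[C@H]2c1c(OCc3ccccc3)cc(OCc3ccccc3)c2c1O[C@H](c1ccc(OCc3ccccc3)c(OCc3ccccc3)c1)[C@H](OCc3ccccc3)C2 | intermediate
12 | (3R)-3-benzoyloxy-5,7-bis(benzyloxy)-8-bromo-4-(penta-O-benzyl-epicatechin-8-yl)chroman-2-ol, benzoate trans to the C4 aryl group, anomer mixture | Brc1c(OCc3ccccc3)cc(OCc3ccccc3)c2c1OC(O)[C@H](OC(=O)c3ccccc3)[C@H]2c1c(OCc3ccccc3)cc(OCc3ccccc3)c2c1O[C@H](c1ccc(OCc3ccccc3)c(OCc3ccccc3)c1)[C@H](OCc3ccccc3)C2 | intermediate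
13 | methyl acetal of 12 (2-methoxy, 3-benzoyloxy) | Brc1c(OCc3ccccc3)cc(OCc3ccccc3)c2c1OC(OC)[C@H](OC(=O)c3ccccc3)[C@H]2c1c(OCc3ccccc3)cc(OCc3ccccc3)c2c1O[C@H](c1ccc(OCc3ccccc3)c(OCc3ccccc3)c1)[C@H](OCc3ccccc3)C2 | intermediate
14 | (3R)-5,7-bis(benzyloxy)-8-bromo-2-methoxy-4-(penta-O-benzyl-epicatechin-8-yl)chroman-3-ol | Brc1c(OCc3ccccc3)cc(OCc3ccccc3)c2c1OC(OC)[C@H](O)[C@H]2c1c(OCc3ccccc3)cc(OCc3ccccc3)c2c1O[C@H](c1ccc(OCc3ccccc3)c(OCc3ccccc3)c1)[C@H](OCc3ccccc3)C2 | intermediate
15 | (3R)-3,5,7-tris(benzyloxy)-8-bromo-2-methoxy-4-(penta-O-benzyl-epicatechin-8-yl)chroman | Brc1c(OCc3ccccc3)cc(OCc3ccccc3)c2c1OC(OC)[C@H](OCc3ccccc3)[C@H]2c1c(OCc3ccccc3)cc(OCc3ccccc3)c2c1O[C@H](c1ccc(OCc3ccccc3)c(OCc3ccccc3)c1)[C@H](OCc3ccccc3)C2 | intermediate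
16 | 4-bromo-1,2-bis(benzyloxy)benzene | Brc1ccc(OCc2ccccc2)c(OCc2ccccc2)c1 | starting material
17 | [3,4-bis(benzyloxy)phenyl]lithium | [Li]c1ccc(OCc2ccccc2)c(OCc2ccccc2)c1 | intermediate
18 | lithium [3,4-bis(benzyloxy)phenyl]tri(propan-2-yloxy)borate | [Li+].CC(C)O[B-](OC(C)C)(OC(C)C)c1ccc(OCc2ccccc2)c(OCc2ccccc2)c1 | intermediate
19 | potassium [3,4-bis(benzyloxy)phenyl]trifluoroborate | [K+].F[B-](F)(F)c1ccc(OCc2ccccc2)c(OCc2ccccc2)c1 | intermediate
20 | 8-bromo-deca-O-benzyl-[epicatechin-(4β→8)-epicatechin] | Brc1c(OCc3ccccc3)cc(OCc3ccccc3)c2c1O[C@H](c1ccc(OCc3ccccc3)c(OCc3ccccc3)c1)[C@H](OCc3ccccc3)[C@H]2c1c(OCc3ccccc3)cc(OCc3ccccc3)c2c1O[C@H](c1ccc(OCc3ccccc3)c(OCc3ccccc3)c1)[C@H](OCc3ccccc3)C2 | intermediate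
21 | 8-[(E)-3,3-diethoxyprop-1-enyl]-deca-O-benzyl-[epicatechin-(4β→8)-epicatechin] | CCOC(OCC)/C=C/c1c(OCc3ccccc3)cc(OCc3ccccc3)c2c1O[C@H](c1ccc(OCc3ccccc3)c(OCc3ccccc3)c1)[C@H](OCc3ccccc3)[C@H]2c1c(OCc3ccccc3)cc(OCc3ccccc3)c2c1O[C@H](c1ccc(OCc3ccccc3)c(OCc3ccccc3)c1)[C@H](OCc3ccccc3)C2 | intermediate
22 | (E)-3-{deca-O-benzyl-[epicatechin-(4β→8)-epicatechin]-8-yl}prop-2-enal | O=C/C=C/c1c(OCc3ccccc3)cc(OCc3ccccc3)c2c1O[C@H](c1ccc(OCc3ccccc3)c(OCc3ccccc3)c1)[C@H](OCc3ccccc3)[C@H]2c1c(OCc3ccccc3)cc(OCc3ccccc3)c2c1O[C@H](c1ccc(OCc3ccccc3)c(OCc3ccccc3)c1)[C@H](OCc3ccccc3)C2 | intermediate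
23 | trimer-stage chroman-2-ol: 5,7-bis(benzyloxy)-8-bromo-4-{deca-O-benzyl-[epicatechin-(4β→8)-epicatechin]-8-yl}chroman-2-ol, C4 as in a 4β-linked unit, C3 unsubstituted | Brc1c(OCc3ccccc3)cc(OCc3ccccc3)c2c1OC(O)C[C@H]2c1c(OCc3ccccc3)cc(OCc3ccccc3)c2c1O[C@H](c1ccc(OCc3ccccc3)c(OCc3ccccc3)c1)[C@H](OCc3ccccc3)[C@H]2c1c(OCc3ccccc3)cc(OCc3ccccc3)c2c1O[C@H](c1ccc(OCc3ccccc3)c(OCc3ccccc3)c1)[C@H](OCc3ccccc3)C2 | intermediate
24 | trimer-stage lactol: (3R)-3-benzoyloxy analogue of 23, benzoate trans to the C4 aryl group, anomer mixture | Brc1c(OCc3ccccc3)cc(OCc3ccccc3)c2c1OC(O)[C@H](OC(=O)c3ccccc3)[C@H]2c1c(OCc3ccccc3)cc(OCc3ccccc3)c2c1O[C@H](c1ccc(OCc3ccccc3)c(OCc3ccccc3)c1)[C@H](OCc3ccccc3)[C@H]2c1c(OCc3ccccc3)cc(OCc3ccccc3)c2c1O[C@H](c1ccc(OCc3ccccc3)c(OCc3ccccc3)c1)[C@H](OCc3ccccc3)C2 | intermediate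
25 | methyl acetal of 24 (2-methoxy, 3-benzoyloxy) | Brc1c(OCc3ccccc3)cc(OCc3ccccc3)c2c1OC(OC)[C@H](OC(=O)c3ccccc3)[C@H]2c1c(OCc3ccccc3)cc(OCc3ccccc3)c2c1O[C@H](c1ccc(OCc3ccccc3)c(OCc3ccccc3)c1)[C@H](OCc3ccccc3)[C@H]2c1c(OCc3ccccc3)cc(OCc3ccccc3)c2c1O[C@H](c1ccc(OCc3ccccc3)c(OCc3ccccc3)c1)[C@H](OCc3ccccc3)C2 | intermediate
26 | trimer-stage 2-methoxy-chroman-3-ol (benzoate of 25 removed) | Brc1c(OCc3ccccc3)cc(OCc3ccccc3)c2c1OC(OC)[C@H](O)[C@H]2c1c(OCc3ccccc3)cc(OCc3ccccc3)c2c1O[C@H](c1ccc(OCc3ccccc3)c(OCc3ccccc3)c1)[C@H](OCc3ccccc3)[C@H]2c1c(OCc3ccccc3)cc(OCc3ccccc3)c2c1O[C@H](c1ccc(OCc3ccccc3)c(OCc3ccccc3)c1)[C@H](OCc3ccccc3)C2 | intermediate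
27 | trimer-stage 3-O-benzyl methyl acetal | Brc1c(OCc3ccccc3)cc(OCc3ccccc3)c2c1OC(OC)[C@H](OCc3ccccc3)[C@H]2c1c(OCc3ccccc3)cc(OCc3ccccc3)c2c1O[C@H](c1ccc(OCc3ccccc3)c(OCc3ccccc3)c1)[C@H](OCc3ccccc3)[C@H]2c1c(OCc3ccccc3)cc(OCc3ccccc3)c2c1O[C@H](c1ccc(OCc3ccccc3)c(OCc3ccccc3)c1)[C@H](OCc3ccccc3)C2 | intermediate
28 | 8-bromo-pentadeca-O-benzyl-[epicatechin-(4β→8)-epicatechin-(4β→8)-epicatechin] | Brc1c(OCc3ccccc3)cc(OCc3ccccc3)c2c1O[C@H](c1ccc(OCc3ccccc3)c(OCc3ccccc3)c1)[C@H](OCc3ccccc3)[C@H]2c1c(OCc3ccccc3)cc(OCc3ccccc3)c2c1O[C@H](c1ccc(OCc3ccccc3)c(OCc3ccccc3)c1)[C@H](OCc3ccccc3)[C@H]2c1c(OCc3ccccc3)cc(OCc3ccccc3)c2c1O[C@H](c1ccc(OCc3ccccc3)c(OCc3ccccc3)c1)[C@H](OCc3ccccc3)C2 | intermediate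
29 | 8-[(E)-3,3-diethoxyprop-1-enyl]-pentadeca-O-benzyl trimer | CCOC(OCC)/C=C/c1c(OCc3ccccc3)cc(OCc3ccccc3)c2c1O[C@H](c1ccc(OCc3ccccc3)c(OCc3ccccc3)c1)[C@H](OCc3ccccc3)[C@H]2c1c(OCc3ccccc3)cc(OCc3ccccc3)c2c1O[C@H](c1ccc(OCc3ccccc3)c(OCc3ccccc3)c1)[C@H](OCc3ccccc3)[C@H]2c1c(OCc3ccccc3)cc(OCc3ccccc3)c2c1O[C@H](c1ccc(OCc3ccccc3)c(OCc3ccccc3)c1)[C@H](OCc3ccccc3)C2 | intermediate
30 | (E)-3-{pentadeca-O-benzyl-[epicatechin-(4β→8)-epicatechin-(4β→8)-epicatechin]-8-yl}prop-2-enal | O=C/C=C/c1c(OCc3ccccc3)cc(OCc3ccccc3)c2c1O[C@H](c1ccc(OCc3ccccc3)c(OCc3ccccc3)c1)[C@H](OCc3ccccc3)[C@H]2c1c(OCc3ccccc3)cc(OCc3ccccc3)c2c1O[C@H](c1ccc(OCc3ccccc3)c(OCc3ccccc3)c1)[C@H](OCc3ccccc3)[C@H]2c1c(OCc3ccccc3)cc(OCc3ccccc3)c2c1O[C@H](c1ccc(OCc3ccccc3)c(OCc3ccccc3)c1)[C@H](OCc3ccccc3)C2 | intermediate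
31 | tetramer-stage chroman-2-ol: 5,7-bis(benzyloxy)-4-(pentadeca-O-benzyl trimer-8-yl)chroman-2-ol, C4 as in a 4β-linked unit, C3 unsubstituted | C(c3ccccc3)Oc1cc(OCc3ccccc3)c2c(c1)OC(O)C[C@H]2c1c(OCc3ccccc3)cc(OCc3ccccc3)c2c1O[C@H](c1ccc(OCc3ccccc3)c(OCc3ccccc3)c1)[C@H](OCc3ccccc3)[C@H]2c1c(OCc3ccccc3)cc(OCc3ccccc3)c2c1O[C@H](c1ccc(OCc3ccccc3)c(OCc3ccccc3)c1)[C@H](OCc3ccccc3)[C@H]2c1c(OCc3ccccc3)cc(OCc3ccccc3)c2c1O[C@H](c1ccc(OCc3ccccc3)c(OCc3ccccc3)c1)[C@H](OCc3ccccc3)C2 | intermediate
32 | tetramer-stage lactol: (3R)-3-benzoyloxy-5,7-bis(benzyloxy)-4-(pentadeca-O-benzyl trimer-8-yl)chroman-2-ol, benzoate trans to the C4 aryl group, anomer mixture | C(c3ccccc3)Oc1cc(OCc3ccccc3)c2c(c1)OC(O)[C@H](OC(=O)c3ccccc3)[C@H]2c1c(OCc3ccccc3)cc(OCc3ccccc3)c2c1O[C@H](c1ccc(OCc3ccccc3)c(OCc3ccccc3)c1)[C@H](OCc3ccccc3)[C@H]2c1c(OCc3ccccc3)cc(OCc3ccccc3)c2c1O[C@H](c1ccc(OCc3ccccc3)c(OCc3ccccc3)c1)[C@H](OCc3ccccc3)[C@H]2c1c(OCc3ccccc3)cc(OCc3ccccc3)c2c1O[C@H](c1ccc(OCc3ccccc3)c(OCc3ccccc3)c1)[C@H](OCc3ccccc3)C2 | intermediate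
33 | methyl acetal of 32 (2-methoxy, 3-benzoyloxy) | C(c3ccccc3)Oc1cc(OCc3ccccc3)c2c(c1)OC(OC)[C@H](OC(=O)c3ccccc3)[C@H]2c1c(OCc3ccccc3)cc(OCc3ccccc3)c2c1O[C@H](c1ccc(OCc3ccccc3)c(OCc3ccccc3)c1)[C@H](OCc3ccccc3)[C@H]2c1c(OCc3ccccc3)cc(OCc3ccccc3)c2c1O[C@H](c1ccc(OCc3ccccc3)c(OCc3ccccc3)c1)[C@H](OCc3ccccc3)[C@H]2c1c(OCc3ccccc3)cc(OCc3ccccc3)c2c1O[C@H](c1ccc(OCc3ccccc3)c(OCc3ccccc3)c1)[C@H](OCc3ccccc3)C2 | intermediate
34 | tetramer-stage 2-methoxy-chroman-3-ol (benzoate of 33 removed) | C(c3ccccc3)Oc1cc(OCc3ccccc3)c2c(c1)OC(OC)[C@H](O)[C@H]2c1c(OCc3ccccc3)cc(OCc3ccccc3)c2c1O[C@H](c1ccc(OCc3ccccc3)c(OCc3ccccc3)c1)[C@H](OCc3ccccc3)[C@H]2c1c(OCc3ccccc3)cc(OCc3ccccc3)c2c1O[C@H](c1ccc(OCc3ccccc3)c(OCc3ccccc3)c1)[C@H](OCc3ccccc3)[C@H]2c1c(OCc3ccccc3)cc(OCc3ccccc3)c2c1O[C@H](c1ccc(OCc3ccccc3)c(OCc3ccccc3)c1)[C@H](OCc3ccccc3)C2 | intermediate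
35 | tetramer-stage 3-O-benzyl methyl acetal | C(c3ccccc3)Oc1cc(OCc3ccccc3)c2c(c1)OC(OC)[C@H](OCc3ccccc3)[C@H]2c1c(OCc3ccccc3)cc(OCc3ccccc3)c2c1O[C@H](c1ccc(OCc3ccccc3)c(OCc3ccccc3)c1)[C@H](OCc3ccccc3)[C@H]2c1c(OCc3ccccc3)cc(OCc3ccccc3)c2c1O[C@H](c1ccc(OCc3ccccc3)c(OCc3ccccc3)c1)[C@H](OCc3ccccc3)[C@H]2c1c(OCc3ccccc3)cc(OCc3ccccc3)c2c1O[C@H](c1ccc(OCc3ccccc3)c(OCc3ccccc3)c1)[C@H](OCc3ccccc3)C2 | intermediate
36 | eicosa-O-benzyl cinnamtannin A2 | C(c3ccccc3)Oc1cc(OCc3ccccc3)c2c(c1)O[C@H](c1ccc(OCc3ccccc3)c(OCc3ccccc3)c1)[C@H](OCc3ccccc3)[C@H]2c1c(OCc3ccccc3)cc(OCc3ccccc3)c2c1O[C@H](c1ccc(OCc3ccccc3)c(OCc3ccccc3)c1)[C@H](OCc3ccccc3)[C@H]2c1c(OCc3ccccc3)cc(OCc3ccccc3)c2c1O[C@H](c1ccc(OCc3ccccc3)c(OCc3ccccc3)c1)[C@H](OCc3ccccc3)[C@H]2c1c(OCc3ccccc3)cc(OCc3ccccc3)c2c1O[C@H](c1ccc(OCc3ccccc3)c(OCc3ccccc3)c1)[C@H](OCc3ccccc3)C2 | intermediate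
37 | cinnamtannin A2 | Oc1cc(O)c2c(c1)O[C@H](c1ccc(O)c(O)c1)[C@H](O)[C@H]2c1c(O)cc(O)c2c1O[C@H](c1ccc(O)c(O)c1)[C@H](O)[C@H]2c1c(O)cc(O)c2c1O[C@H](c1ccc(O)c(O)c1)[C@H](O)[C@H]2c1c(O)cc(O)c2c1O[C@H](c1ccc(O)c(O)c1)[C@H](O)C2 | target

## Step count and least certain steps

Total: 20 steps. Longest linear sequence: 18 steps (steps 1–3, 5–7 and 9–20, from 1 to 37); steps 4 and 8 are side branches.

The three steps that carry the label "Proposed new method:" (5, 11 and 16) are the least certain. They are given in route order; step 16, the key step, is the most demanding of them.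

**Step 5.** The conjugate addition may be slow, because the iminium ion of a 2,4,6-trioxygenated cinnamaldehyde is a stabilised, hindered electrophile and the bromophenol is a weaker nucleophile than its parent. The benzoyloxylation may also lose selectivity if the imidazolidinone, which favours the opposite C3 configuration, competes with the pyrrolidine for enamine formation. Fallback with known chemistry, from 4: benzylic oxidation at C4 with DDQ in the presence of 2-ethoxyethanol would give 8-bromo-4β-(2-ethoxyethoxy)-penta-O-benzyl-epicatechin F1. Me3SiOTf in CH2Cl2 at −78 °C ionises F1, and the C4 cation is captured by C8 of an excess of 3, anti to the C3 benzyloxy group. This returns to the route at 20 and bypasses steps 5–9; the bromine on F1 prevents self-condensation.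

**Step 11.** The same processes may fail as in step 5, and the larger aryl group on the enal further slows the iminium addition. Fallback, from 20: bromine–lithium exchange with n-BuLi at −78 °C and protonation would give deca-O-benzyl-[epicatechin-(4β→8)-epicatechin] F2. Condensation of F2, through C8 of its upper unit, with the electrophile F1 under Me3SiOTf at −78 °C rejoins the route at 28.

**Step 16 (key step).** On the trimer the iminium addition is slowest and facial shielding by the catalyst may be partly overridden by the oligomer chain. The unblocked ring A of 8 allows a second alkylation. The peroxide may oxidise leftover phenol and the amines before the enamine step is complete. The C3 oxygenation is a case of double stereodifferentiation that may be mismatched. Fallback, from 28: debromination as above would give pentadeca-O-benzyl-[epicatechin-(4β→8)-epicatechin-(4β→8)-epicatechin] F3. Me3SiOTf-mediated condensation with F1 would give 8-bromo-eicosa-O-benzyl cinnamtannin A2 F4. Hydrogenolysis with H2 and Pd(OH)2 on carbon in the presence of Et3N removes the twenty benzyl groups and the bromine and arrives at 37.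

**Step 9 (and in the same way steps 14 and 19).** Facial selectivity at C2 may be poor if the oxocarbenium ion reacts through the conformer with the C4 aryl group axial. The cation may also alkylate an A ring of another molecule instead of accepting the aryl group from boron, the Lewis acid may cleave an interflavan bond, or the ring C–O bond may ionise instead of the methoxy group.

**Step 15 (and in the same way steps 3 and 10).** Oxidative addition into the hindered, electron-rich C8–Br bond of the trimer may be slow, so that protodeboronation of 5 and hydrodebromination take over. Fallback, from 28: bromine–lithium exchange with n-BuLi at −78 °C and quenching with DMF would give the 8-carbaldehyde F5. Wittig olefination with Ph3P=CHCHO in toluene at 80 °C gives the (E)-enal 30.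

## Further compounds

F1 | step 5 | 8-bromo-4β-(2-ethoxyethoxy)-3,5,7,3',4'-penta-O-benzyl-(−)-epicatechin | Brc1c(OCc3ccccc3)cc(OCc3ccccc3)c2c1O[C@H](c1ccc(OCc3ccccc3)c(OCc3ccccc3)c1)[C@H](OCc3ccccc3)[C@H]2OCCOCC
F2 | step 11 | deca-O-benzyl-[epicatechin-(4β→8)-epicatechin] | C(c3ccccc3)Oc1cc(OCc3ccccc3)c2c(c1)O[C@H](c1ccc(OCc3ccccc3)c(OCc3ccccc3)c1)[C@H](OCc3ccccc3)[C@H]2c1c(OCc3ccccc3)cc(OCc3ccccc3)c2c1O[C@H](c1ccc(OCc3ccccc3)c(OCc3ccccc3)c1)[C@H](OCc3ccccc3)C2
F3 | step 16 | pentadeca-O-benzyl-[epicatechin-(4β→8)-epicatechin-(4β→8)-epicatechin] | C(c3ccccc3)Oc1cc(OCc3ccccc3)c2c(c1)O[C@H](c1ccc(OCc3ccccc3)c(OCc3ccccc3)c1)[C@H](OCc3ccccc3)[C@H]2c1c(OCc3ccccc3)cc(OCc3ccccc3)c2c1O[C@H](c1ccc(OCc3ccccc3)c(OCc3ccccc3)c1)[C@H](OCc3ccccc3)[C@H]2c1c(OCc3ccccc3)cc(OCc3ccccc3)c2c1O[C@H](c1ccc(OCc3ccccc3)c(OCc3ccccc3)c1)[C@H](OCc3ccccc3)C2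
F4 | step 16 | 8-bromo-eicosa-O-benzyl cinnamtannin A2 (bromine on C8 of unit 1) | Brc1c(OCc3ccccc3)cc(OCc3ccccc3)c2c1O[C@H](c1ccc(OCc3ccccc3)c(OCc3ccccc3)c1)[C@H](OCc3ccccc3)[C@H]2c1c(OCc3ccccc3)cc(OCc3ccccc3)c2c1O[C@H](c1ccc(OCc3ccccc3)c(OCc3ccccc3)c1)[C@H](OCc3ccccc3)[C@H]2c1c(OCc3ccccc3)cc(OCc3ccccc3)c2c1O[C@H](c1ccc(OCc3ccccc3)c(OCc3ccccc3)c1)[C@H](OCc3ccccc3)[C@H]2c1c(OCc3ccccc3)cc(OCc3ccccc3)c2c1O[C@H](c1ccc(OCc3ccccc3)c(OCc3ccccc3)c1)[C@H](OCc3ccccc3)C2
F5 | step 15 | pentadeca-O-benzyl-[epicatechin-(4β→8)-epicatechin-(4β→8)-epicatechin]-8-carbaldehyde | O=Cc1c(OCc3ccccc3)cc(OCc3ccccc3)c2c1O[C@H](c1ccc(OCc3ccccc3)c(OCc3ccccc3)c1)[C@H](OCc3ccccc3)[C@H]2c1c(OCc3ccccc3)cc(OCc3ccccc3)c2c1O[C@H](c1ccc(OCc3ccccc3)c(OCc3ccccc3)c1)[C@H](OCc3ccccc3)[C@H]2c1c(OCc3ccccc3)cc(OCc3ccccc3)c2c1O[C@H](c1ccc(OCc3ccccc3)c(OCc3ccccc3)c1)[C@H](OCc3ccccc3)C2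
A1 | alternative 1 | benzannulation product: pentadeca-O-benzyl trimer bonded through C4 of unit 3 to C8 of a new ring A (free C8a phenol, C7 triisopropylsilyl ether, C5 benzyl ether) carrying the open C4–C3–C2 chain of unit 4 | C(c3ccccc3)Oc1cc(OCc3ccccc3)c2c(c1)O[C@H](c1ccc(OCc3ccccc3)c(OCc3ccccc3)c1)[C@H](OCc3ccccc3)[C@H]2c1c(OCc3ccccc3)cc(OCc3ccccc3)c2c1O[C@H](c1ccc(OCc3ccccc3)c(OCc3ccccc3)c1)[C@H](OCc3ccccc3)[C@H]2c1c(OCc3ccccc3)cc(OCc3ccccc3)c2c1O[C@H](c1ccc(OCc3ccccc3)c(OCc3ccccc3)c1)[C@H](OCc3ccccc3)[C@H]2c1c(O[Si](C(C)C)(C(C)C)C(C)C)cc(OCc3ccccc3)c(c1O)C[C@@H](OCc3ccccc3)[C@@H](O[Si](C)(C)C(C)(C)C)c1ccc(OCc3ccccc3)c(OCc3ccccc3)c1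
A2 | alternative 1 | pentadeca-O-benzyl trimer with a (triisopropylsilyloxy)ethynyl group at C4β of unit 3 | C(c3ccccc3)Oc1cc(OCc3ccccc3)c2c(c1)O[C@H](c1ccc(OCc3ccccc3)c(OCc3ccccc3)c1)[C@H](OCc3ccccc3)[C@H]2c1c(OCc3ccccc3)cc(OCc3ccccc3)c2c1O[C@H](c1ccc(OCc3ccccc3)c(OCc3ccccc3)c1)[C@H](OCc3ccccc3)[C@H]2c1c(OCc3ccccc3)cc(OCc3ccccc3)c2c1O[C@H](c1ccc(OCc3ccccc3)c(OCc3ccccc3)c1)[C@H](OCc3ccccc3)[C@H]2C#CO[Si](C(C)C)(C(C)C)C(C)C
A3 | alternative 1 | 3,6-bis(benzyloxy)-7-[3,4-bis(benzyloxy)phenyl]-7-(tert-butyldimethylsilyloxy)-1-diazohept-3-en-2-one | [N-]=[N+]=CC(=O)C(OCc1ccccc1)=CC[C@@H](OCc1ccccc1)[C@@H](O[Si](C)(C)C(C)(C)C)c1ccc(OCc2ccccc2)c(OCc2ccccc2)c1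
A4 | alternative 2 | hexadeca-O-benzyl cinnamtannin A2 (all phenols benzylated, 3-hydroxyls free) | C(c3ccccc3)Oc1cc(OCc3ccccc3)c2c(c1)O[C@H](c1ccc(OCc3ccccc3)c(OCc3ccccc3)c1)[C@H](O)[C@H]2c1c(OCc3ccccc3)cc(OCc3ccccc3)c2c1O[C@H](c1ccc(OCc3ccccc3)c(OCc3ccccc3)c1)[C@H](O)[C@H]2c1c(OCc3ccccc3)cc(OCc3ccccc3)c2c1O[C@H](c1ccc(OCc3ccccc3)c(OCc3ccccc3)c1)[C@H](O)[C@H]2c1c(OCc3ccccc3)cc(OCc3ccccc3)c2c1O[C@H](c1ccc(OCc3ccccc3)c(OCc3ccccc3)c1)[C@H](O)C2
A5 | alternative 2 | open tetra-ene: four ring A units with C8a tert-butyldimethylsilyl ethers, joined through the three C4 methine carbons, each C4 carrying a (Z)-2-[3,4-bis(benzyloxy)phenyl]ethenyl group | C(c3ccccc3)Oc1cc(OCc3ccccc3)c(c(c1)O[Si](C)(C)C(C)(C)C)[C@@H](/C=C\c1ccc(OCc3ccccc3)c(OCc3ccccc3)c1)c1c(OCc3ccccc3)cc(OCc3ccccc3)c(c1O[Si](C)(C)C(C)(C)C)[C@@H](/C=C\c1ccc(OCc3ccccc3)c(OCc3ccccc3)c1)c1c(OCc3ccccc3)cc(OCc3ccccc3)c(c1O[Si](C)(C)C(C)(C)C)[C@@H](/C=C\c1ccc(OCc3ccccc3)c(OCc3ccccc3)c1)c1c(OCc3ccccc3)cc(OCc3ccccc3)c(c1O[Si](C)(C)C(C)(C)C)C/C=C\c1ccc(OCc3ccccc3)c(OCc3ccccc3)c1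
A6 | alternative 3 | eicosa-O-benzyl cinnamtannin A2 (identical with 36) | C(c3ccccc3)Oc1cc(OCc3ccccc3)c2c(c1)O[C@H](c1ccc(OCc3ccccc3)c(OCc3ccccc3)c1)[C@H](OCc3ccccc3)[C@H]2c1c(OCc3ccccc3)cc(OCc3ccccc3)c2c1O[C@H](c1ccc(OCc3ccccc3)c(OCc3ccccc3)c1)[C@H](OCc3ccccc3)[C@H]2c1c(OCc3ccccc3)cc(OCc3ccccc3)c2c1O[C@H](c1ccc(OCc3ccccc3)c(OCc3ccccc3)c1)[C@H](OCc3ccccc3)[C@H]2c1c(OCc3ccccc3)cc(OCc3ccccc3)c2c1O[C@H](c1ccc(OCc3ccccc3)c(OCc3ccccc3)c1)[C@H](OCc3ccccc3)C2
A7 | alternative 3 | open-chain tris-carbinol: penta-O-benzyl-epicatechin whose C8 carries a chain of three 1-hydroxy-2-benzyloxy-3-[3,4-bis(benzyloxy)phenyl]-3-(3,5-bis(benzyloxy)phenoxy)propyl units, each aryl ether ring bearing the next carbinol ortho to its ether oxygen | C(c3ccccc3)Oc1cc(OCc3ccccc3)cc(c1)O[C@H](c1ccc(OCc3ccccc3)c(OCc3ccccc3)c1)[C@H](OCc3ccccc3)C(O)c1c(OCc3ccccc3)cc(OCc3ccccc3)cc1O[C@H](c1ccc(OCc3ccccc3)c(OCc3ccccc3)c1)[C@H](OCc3ccccc3)C(O)c1c(OCc3ccccc3)cc(OCc3ccccc3)cc1O[C@H](c1ccc(OCc3ccccc3)c(OCc3ccccc3)c1)[C@H](OCc3ccccc3)C(O)c1c(OCc3ccccc3)cc(OCc3ccccc3)c2c1O[C@H](c1ccc(OCc3ccccc3)c(OCc3ccccc3)c1)[C@H](OCc3ccccc3)C2
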